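**Plan**

1. Retrosynthesis: after unmasking of the esters, the C9–C10 bond of the target gibberellin is cut by a retro-1,2-shift that puts the formyl carbon C20 back into ring B between C9 and C10. The six-membered ring C5–C6–C8–C9–C20–C10 (C10=C20) is then cut at C5–C6 and C8–C9 by a retro-Diels–Alder reaction, and C9–C11 by a B-alkyl Suzuki coupling.
2. Enabling feature: C20 is a one-carbon branch on quaternary C10, flanked by C5 and C9, so ring B plus C20 is a cyclohexene. C7 on C6 makes C6=C8 (exocyclic on ring D) an acrylate-type dienophile for the diene C5=C10–C20=C9 on ring A.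
3. Forward: a ring A dienyl iodide and a ring D alkylidene ester are joined to a triene. One intramolecular cycloaddition forms ring C, the C20-enlarged ring B and quaternary C8 (the bicyclo[3.2.1]octane of rings C and D).
4. Then: C19-carboxyl-directed iodolactone, α-epoxide, ring D enone, 15β-alcohol, Meinwald contraction to ring B with C10–CHO, hydrolysis.
5. Stereochemistry: C4 by asymmetric phase-transfer methylation; C13 from (S)-4-silyloxycyclopentenone; C5, C8, C9 (and C6, later equilibrated) from the cycloaddition, relayed from C13 through the bridge; C10 from the α-epoxide by the stereospecific shift; C15 by exo hydride delivery.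

Key step: step 11

Remark: atoms carry ent-gibberellane numbers (C1–C20). Compounds 18–27 have the B-homo skeleton: ring A (C1–C5, C10) is fused at C5–C10 to the six-membered ring C5–C6–C8–C9–C20–C10, which is fused at C8–C9 to the bicyclo[3.2.1]octane of ring C (C8, C9, C11–C14) and ring D (C8, C14, C13, C16, C15).
Remark: α and β are used as in the gibberellin series: H5, H9, the C7 carboxyl on C6 and C15 on C8 are β; C19, C20 and C14 are α; a 15β substituent lies on the face of ring D that carries the C9–C11–C12 bridge (endo).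
Remark: the target is taken as the open 20-aldehyde 7,19-diacid as drawn; in solution it may equilibrate with its 19,20-lactol.

**Route**

Step 1
Reactants: 1 tert-butyl 2-oxocyclohexane-1-carboxylate
Product: 2 tert-butyl (1R)-1-methyl-2-oxocyclohexane-1-carboxylate
Conditions: MeI, CsOH·H2O, N-(9-anthracenylmethyl)cinchoninium chloride (10 mol %), toluene, −40 °C
Reagents that add atoms: iodomethane, CI
Why: Enantioselective phase-transfer alkylation of a cyclic β-keto ester: the chiral ammonium–enolate ion pair exposes one enolate face to MeI and sets quaternary C4 (the pseudoenantiomeric cinchonidinium salt is taken if the facial sense proves opposite).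

Step 2
Reactants: 2 tert-butyl (1R)-1-methyl-2-oxocyclohexane-1-carboxylate
Product: 3 tert-butyl (1R,3Z)-3-(hydroxymethylidene)-1-methyl-2-oxocyclohexane-1-carboxylate
Conditions: NaH, HCO2Et, THF, 0 °C to rt; then 1 M HCl
Reagents that add atoms: ethyl formate, CCOC=O
Why: Claisen formylation at the only enolisable α-carbon (the other is quaternary) brings in C20 on the future C10.

Step 3
Reactants: 3 tert-butyl (1R,3Z)-3-(hydroxymethylidene)-1-methyl-2-oxocyclohexane-1-carboxylate
Product: 4 tert-butyl (1R,3E)-1-methyl-2-oxo-3-[(propan-2-yloxy)methylidene]cyclohexane-1-carboxylate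
Conditions: K2CO3, 2-iodopropane, DMF, rt
Reagents that add atoms: 2-iodopropane, CC(C)I
Why: O-alkylation of the β-keto aldehyde enol gives the vinylogous ester needed for the carbonyl transposition.

Step 4
Reactants: 4 tert-butyl (1R,3E)-1-methyl-2-oxo-3-[(propan-2-yloxy)methylidene]cyclohexane-1-carboxylate
Product: 6 tert-butyl (1R)-3-formyl-1-methylcyclohex-2-ene-1-carboxylate, via allylic aluminium alkoxide 5 (not isolated)
Conditions: i-Bu2AlH, CH2Cl2, −78 °C; then 1 M HCl, THF, 0 °C
Reagents that add atoms: water, O
Why: 1,2-Reduction of the vinylogous ester and acid-induced allylic transposition with hydrolysis (a Stork–Danheiser-type carbonyl transposition) should place the double bond at C5=C10 and unveil the C20 aldehyde, the hindered tert-butyl ester being spared at −78 °C.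

Step 5
Reactants: 6 tert-butyl (1R)-3-formyl-1-methylcyclohex-2-ene-1-carboxylate
Product: 7 tert-butyl (1R)-3-[(E)-2-iodoethenyl]-1-methylcyclohex-2-ene-1-carboxylate
Conditions: CrCl2, CHI3, THF, 0 °C
Reagents that add atoms: iodoform, IC(I)I
Why: Takai olefination through the gem-dichromium reagent should give the E dienyl iodide, which fixes the C20=C9 geometry of the diene and provides C9.

Step 6
Reactants: 8 (4S)-4-[(tert-butyldimethylsilyl)oxy]cyclopent-2-en-1-one
Product: 10 (4R)-4-ethenylcyclopent-2-en-1-one, via trans silyloxy ketone 9 (not isolated)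
Conditions: CH2=CHMgBr, CuBr·SMe2 (20 mol %), THF, −78 °C; aq NH4Cl; then DBU, CH2Cl2, 0 °C
Reagents that add atoms: vinylmagnesium bromide, C=C[Mg]Br
Why: Copper-catalysed conjugate addition anti to the silyloxy group sets C13, and E1cB loss of silanolate through the other α-carbon transposes the enone (addition–elimination), so that C8 becomes the enone α-carbon.

Step 7
Reactants: 10 (4R)-4-ethenylcyclopent-2-en-1-one
Product: 12 methyl 2-[(4R)-4-ethenyl-2-oxocyclopentyl]-2-hydroxyacetate (mixture at the two new centres), via silyl enol ether 11 (not isolated)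
Conditions: [(Ph3P)CuH]6 (2 mol %), PhMe2SiH, toluene, rt; then methyl glyoxylate, Sc(OTf)3 (10 mol %), CH2Cl2, −78 °C; 1 M HCl work-up
Reagents that add atoms: methyl glyoxylate, COC(=O)C=O
Why: Conjugate hydrosilylation gives the enol ether regiospecifically at C8, which deprotonation of the saturated ketone could not, and the Mukaiyama aldol attaches C6–C7; both new centres are erased in step 8.

Step 8
Reactants: 12 methyl 2-[(4R)-4-ethenyl-2-oxocyclopentyl]-2-hydroxyacetate
Product: 14 methyl (2E)-2-[(4R)-4-ethenyl-2-oxocyclopentylidene]acetate, via mesylate 13 (not isolated)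
Conditions: MsCl, Et3N, CH2Cl2, 0 °C to rt
Reagents that add atoms: none
Why: E1cB β-elimination should give the thermodynamically preferred E alkylidene, with the ester on the C14 side, away from the ketone.

Step 9
Reactants: 14 methyl (2E)-2-[(4R)-4-ethenyl-2-oxocyclopentylidene]acetate
Product: 15 methyl (2E)-2-[(8R)-8-ethenyl-1,4-dioxaspiro[4.4]nonan-6-ylidene]acetate
Conditions: (TMSOCH2)2, TMSOTf (5 mol %), CH2Cl2, −78 to −20 °C
Reagents that add atoms: 1,2-bis(trimethylsilyloxy)ethane, C[Si](C)(C)OCCO[Si](C)(C)C
Why: Aprotic silyl-triflate ketalisation masks C15 without moving the ester-conjugated double bond; the dioxolane removes the ketone as a competing endo director and later blocks the unwanted cycloaddition mode.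

Step 10
Reactants: 15 methyl (2E)-2-[(8R)-8-ethenyl-1,4-dioxaspiro[4.4]nonan-6-ylidene]acetate; 7 tert-butyl (1R)-3-[(E)-2-iodoethenyl]-1-methylcyclohex-2-ene-1-carboxylate
Product: 17 tert-butyl (1R)-3-[(1E)-4-[(6E,8R)-6-(2-methoxy-2-oxoethylidene)-1,4-dioxaspiro[4.4]nonan-8-yl]but-1-en-1-yl]-1-methylcyclohex-2-ene-1-carboxylate, via alkylborane 16 (not isolated)
Conditions: 9-BBN dimer, THF, rt; then 7, Pd(dppf)Cl2 (5 mol %), AsPh3, Cs2CO3, DMF/H2O, rt
Reagents that add atoms: none
Why: B-alkyl Suzuki–Miyaura coupling: only the monosubstituted alkene is hydroborated, and coupling with the vinyl iodide forms C9–C11 with retention of the E geometry.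

Step 11
Reactants: 17 tert-butyl (1R)-3-[(1E)-4-[(6E,8R)-6-(2-methoxy-2-oxoethylidene)-1,4-dioxaspiro[4.4]nonan-8-yl]but-1-en-1-yl]-1-methylcyclohex-2-ene-1-carboxylate
Product: 18 B-homo Diels–Alder adduct (C10=C20; 4α-CO2tBu; 4β-Me; H5 β; 6α-CO2Me; H9 β; 15-ethylene ketal)
Conditions: o-dichlorobenzene (high dilution), BHT, 180 °C, sealed tube
Reagents that add atoms: none
Why: Thermal intramolecular Diels–Alder reaction (concerted suprafacial [4+2]; closest known type: cyclisation of 1,3,9-decatrienoates with a trisubstituted dienophile) between the diene C5=C10–C20=C9 and the ester-activated alkene C6=C8. The cycloaddition closes the six-membered ring C5–C6–C8–C9–C20–C10 in the [4+2] mode, and the four-atom tether C11–C12–C13–C14 closes six-membered ring C as the fused ring, which completes the bicyclo[3.2.1]octane with ring D. Quaternary C8 is fixed by the bridge, because C9 can only reach the face of the cyclopentylidene that carries the C13 side chain. C5 and C9 follow from the E diene geometry (H5 and H9 cis), and C6 from the E dienophile geometry (C7 cis to C14; corrected in step 12). The reaction needs the endo mode with C14 and the ester under the diene, which puts H9 cis to C15 and, through the tether, makes the diene react on its face anti to the pseudo-axial C18 methyl of (R)-C4. This mode should be secured by secondary overlap of the ester, by the dioxolane oxygen on the attacked face (it collides with the diene in the other mode) and by the clash of an exo ester with quaternary C4; the regiochemistry is imposed by the tether.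

Step 12
Reactants: 18 B-homo Diels–Alder adduct
Product: 19 6β-CO2Me epimer of the B-homo adduct
Conditions: NaOMe (0.3 equiv), MeOH, 60 °C
Reagents that add atoms: none
Why: Thermodynamic epimerisation through the ester enolate: the 6α ester is cis to quaternary C4 on the neighbouring C5 and syn to C11 across the ring, so equilibration should place it in the 6β position of the target, trans to C4, while the tert-butyl ester is inert to methoxide.

Step 13
Reactants: 19 6β-CO2Me epimer of the B-homo adduct
Product: 21 B-homo 20β-iodo-19,10α-lactone 15-ketone 7-methyl ester, via iodolactone ketal 20 (not isolated)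
Conditions: I2, NaHCO3, MeCN, 0 °C; aq Na2S2O3; then 2 M HCl, THF, rt
Reagents that add atoms: iodine, II; water, O
Why: Iodolactonisation with tert-butyl ester participation: the iodonium forms on the open β face, the axial 4α ester carbonyl attacks tertiary C10 from the α face (5-exo, Markovnikov, trans-diaxial) with loss of isobutene, and the acid then hydrolyses the dioxolane to the C15 ketone.

Step 14
Reactants: 21 B-homo 20β-iodo-19,10α-lactone 15-ketone 7-methyl ester
Product: 22 B-homo 10α,20α-epoxide 15-ketone 7,19-dimethyl ester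
Conditions: NaOMe (3 equiv), MeOH, 50 °C
Reagents that add atoms: sodium methoxide, [Na+].[O-]C
Why: Methanolysis of the lactone frees the C10 alkoxide anti-periplanar to C20–I, and intramolecular SN2 closure (inversion at C20) gives the epoxide on the hindered α face, syn to C19, which a peracid would not reach.

Step 15
Reactants: 22 B-homo 10α,20α-epoxide 15-ketone 7,19-dimethyl ester
Product: 25 B-homo 10α,20α-epoxy-16-methylidene-15-ketone dimethyl ester, via Mannich base 23 (not isolated), via methiodide 24 (not isolated)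
Conditions: LiN(SiMe3)2, THF, −78 °C; CH2=NMe2+ I−, −78 to 0 °C; then MeI, MeOH, rt; then aq NaHCO3, CH2Cl2, rt
Reagents that add atoms: dimethylmethylideneammonium iodide, C=[N+](C)C.[I-]
Why: The ketone can enolise only toward C16 (C8 is quaternary), so Mannich alkylation followed by quaternisation and β-elimination should install the 16-methylidene group (C17).

Step 16
Reactants: 25 B-homo 10α,20α-epoxy-16-methylidene-15-ketone dimethyl ester
Product: 26 B-homo 10α,20α-epoxy-15β-hydroxy-16-methylidene dimethyl ester
Conditions: NaBH4, CeCl3·7H2O, MeOH, −40 °C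
Reagents that add atoms: none
Why: Luche 1,2-reduction: hydride should add from the exo face (the side of the C14 bridge), away from the axial hydrogen on C11 of the three-carbon bridge, as expected for 16-en-15-ones of this bicyclo[3.2.1]octane class, giving the 15β (endo) alcohol of the target.

Step 17
Reactants: 26 B-homo 10α,20α-epoxy-15β-hydroxy-16-methylidene dimethyl ester
Product: 27 15β-acetate of the B-homo epoxy alcohol
Conditions: Ac2O, pyridine, DMAP (cat.), CH2Cl2, rt
Reagents that add atoms: acetic anhydride, CC(=O)OC(C)=O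
Why: Acylation keeps the free hydroxyl from consuming the aluminium Lewis acid of step 18, and the acetate falls off in the final hydrolysis.

Step 18
Reactants: 27 15β-acetate of the B-homo epoxy alcohol
Product: 28 7,19-dimethyl ester 15-acetate of the target gibberellin
Conditions: MeAl(OAr)2 (Ar = 4-bromo-2,6-di-tert-butylphenyl; MABR, 2 equiv), CH2Cl2, −78 to −20 °C
Reagents that add atoms: none
Why: Meinwald rearrangement: the bulky oxophilic Lewis acid lengthens the tertiary C10–O bond and the ring bond C20–C9 shifts to C10 anti to the departing oxygen, so the α-epoxide should deliver C20 as the α-formyl group on quaternary C10, contract the six-membered ring to ring B and retain C9; alkyl rather than hydride shift is the known course for 1-alkylcyclohexene oxides with this reagent.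

Step 19
Reactants: 28 7,19-dimethyl ester 15-acetate of the target gibberellin
Product: 29 target gibberellin (15β-hydroxy-16-methylidene 20-aldehyde 7,19-diacid)
Conditions: LiOH, THF/MeOH/H2O, 45 °C; then 1 M HCl to pH 3
Reagents that add atoms: lithium hydroxide, [Li+].[OH-]
Why: Saponification removes the acetate and the C7 ester, and the hindered axial C19 ester should be opened with anchimeric help from the 1,3-diaxial aldehyde hydrate (through the 19,20-lactol); the non-enolisable aldehyde and the thermodynamically preferred 6β centre survive.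

**Compound list**

1 | tert-butyl 2-oxocyclohexane-1-carboxylate | O=C1CCCCC1C(=O)OC(C)(C)C | starting material
2 | tert-butyl (1R)-1-methyl-2-oxocyclohexane-1-carboxylate | C1CC[C@@](C)(C(=O)OC(C)(C)C)C(=O)C1 | intermediate
3 | tert-butyl (1R,3Z)-3-(hydroxymethylidene)-1-methyl-2-oxocyclohexane-1-carboxylate | C1CC[C@@](C)(C(=O)OC(C)(C)C)C(=O)/C1=C\O | intermediate
4 | tert-butyl (1R,3E)-1-methyl-2-oxo-3-[(propan-2-yloxy)methylidene]cyclohexane-1-carboxylate | C1CC[C@@](C)(C(=O)OC(C)(C)C)C(=O)/C1=C/OC(C)C | intermediate
5 | tert-butyl (1R,3E)-2-hydroxy-1-methyl-3-[(propan-2-yloxy)methylidene]cyclohexane-1-carboxylate, present as its aluminium alkoxide (mixture at C2) | C1CC[C@@](C)(C(=O)OC(C)(C)C)C(O)/C1=C/OC(C)C | intermediate (not isolated)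
6 | tert-butyl (1R)-3-formyl-1-methylcyclohex-2-ene-1-carboxylate | C1CC[C@@](C)(C(=O)OC(C)(C)C)C=C1C=O | intermediate
7 | tert-butyl (1R)-3-[(E)-2-iodoethenyl]-1-methylcyclohex-2-ene-1-carboxylate | C1CC[C@@](C)(C(=O)OC(C)(C)C)C=C1/C=C/I | intermediate
8 | (4S)-4-[(tert-butyldimethylsilyl)oxy]cyclopent-2-en-1-one | O=C1C=C[C@@H](O[Si](C)(C)C(C)(C)C)C1 | starting material
9 | (3R,4S)-4-[(tert-butyldimethylsilyl)oxy]-3-ethenylcyclopentan-1-one | C=C[C@@H]1[C@@H](O[Si](C)(C)C(C)(C)C)CC(=O)C1 | intermediate (not isolated)
10 | (4R)-4-ethenylcyclopent-2-en-1-one | C=C[C@@H]1C=CC(=O)C1 | intermediate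
11 | {[(4R)-4-ethenylcyclopent-1-en-1-yl]oxy}dimethyl(phenyl)silane | C=C[C@@H]1CC=C(O[Si](C)(C)c2ccccc2)C1 | intermediate (not isolated)
12 | methyl 2-[(4R)-4-ethenyl-2-oxocyclopentyl]-2-hydroxyacetate (mixture at the two new centres) | C=C[C@@H]1CC(C(O)C(=O)OC)C(=O)C1 | intermediate
13 | methyl 2-[(4R)-4-ethenyl-2-oxocyclopentyl]-2-[(methanesulfonyl)oxy]acetate | C=C[C@@H]1CC(C(OS(C)(=O)=O)C(=O)OC)C(=O)C1 | intermediate (not isolated)
14 | methyl (2E)-2-[(4R)-4-ethenyl-2-oxocyclopentylidene]acetate | C=C[C@@H]1C/C(=C\C(=O)OC)C(=O)C1 | intermediate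
15 | methyl (2E)-2-[(8R)-8-ethenyl-1,4-dioxaspiro[4.4]nonan-6-ylidene]acetate | C=C[C@@H]1C/C(=C\C(=O)OC)C2(C1)OCCO2 | intermediate
16 | methyl (2E)-2-[(8R)-8-[2-(9-borabicyclo[3.3.1]nonan-9-yl)ethyl]-1,4-dioxaspiro[4.4]nonan-6-ylidene]acetate | C1CCC2CCCC1B2CC[C@@H]3C/C(=C\C(=O)OC)C4(C3)OCCO4 | intermediate (not isolated)
17 | tert-butyl (1R)-3-[(1E)-4-[(6E,8R)-6-(2-methoxy-2-oxoethylidene)-1,4-dioxaspiro[4.4]nonan-8-yl]but-1-en-1-yl]-1-methylcyclohex-2-ene-1-carboxylate | C1CC[C@@](C)(C(=O)OC(C)(C)C)C=C1/C=C/CC[C@@H]2C/C(=C\C(=O)OC)C3(C2)OCCO3 | intermediate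
18 | B-homo Diels–Alder adduct (C10=C20; 4α-CO2tBu; 4β-Me; H5 β; 6α-CO2Me; H9 β; 15-ethylene ketal) | C1[C@@H]2CC[C@H]3C=C4CCC[C@@](C)(C(=O)OC(C)(C)C)[C@H]4[C@@H](C(=O)OC)[C@]3(C2)C15OCCO5 | intermediate
19 | 6β-CO2Me epimer of the B-homo adduct | C1[C@@H]2CC[C@H]3C=C4CCC[C@@](C)(C(=O)OC(C)(C)C)[C@H]4[C@H](C(=O)OC)[C@]3(C2)C15OCCO5 | intermediate
20 | B-homo 20β-iodo-19,10α-lactone 15-ethylene ketal 7-methyl ester | C1[C@@H]2CC[C@H]3[C@H](I)[C@@]45CCC[C@@](C)(C(=O)O4)[C@H]5[C@H](C(=O)OC)[C@]3(C2)C16OCCO6 | intermediate (not isolated)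
21 | B-homo 20β-iodo-19,10α-lactone 15-ketone 7-methyl ester | C1[C@@H]2CC[C@H]3[C@H](I)[C@@]45CCC[C@@](C)(C(=O)O4)[C@H]5[C@H](C(=O)OC)[C@]3(C2)C1=O | intermediate
22 | B-homo 10α,20α-epoxide 15-ketone 7,19-dimethyl ester | C1[C@@H]2CC[C@H]3[C@H]4O[C@]45CCC[C@@](C)(C(=O)OC)[C@H]5[C@H](C(=O)OC)[C@]3(C2)C1=O | intermediate
23 | 16-[(dimethylamino)methyl] derivative of 22 (mixture at C16) | CN(C)CC1[C@@H]2CC[C@H]3[C@H]4O[C@]45CCC[C@@](C)(C(=O)OC)[C@H]5[C@H](C(=O)OC)[C@]3(C2)C1=O | intermediate (not isolated)
24 | 16-[(trimethylammonio)methyl] derivative of 22, iodide | C[N+](C)(C)CC1[C@@H]2CC[C@H]3[C@H]4O[C@]45CCC[C@@](C)(C(=O)OC)[C@H]5[C@H](C(=O)OC)[C@]3(C2)C1=O.[I-] | intermediate (not isolated)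
25 | B-homo 10α,20α-epoxy-16-methylidene-15-ketone dimethyl ester | C=C1[C@@H]2CC[C@H]3[C@H]4O[C@]45CCC[C@@](C)(C(=O)OC)[C@H]5[C@H](C(=O)OC)[C@]3(C2)C1=O | intermediate
26 | B-homo 10α,20α-epoxy-15β-hydroxy-16-methylidene dimethyl ester (OH endo, syn to C11) | C=C1[C@@H]2CC[C@H]3[C@H]4O[C@]45CCC[C@@](C)(C(=O)OC)[C@H]5[C@H](C(=O)OC)[C@]3(C2)[C@@H]1O | intermediate
27 | 15β-acetate of the B-homo epoxy alcohol | C=C1[C@@H]2CC[C@H]3[C@H]4O[C@]45CCC[C@@](C)(C(=O)OC)[C@H]5[C@H](C(=O)OC)[C@]3(C2)[C@@H]1OC(C)=O | intermediate
28 | 7,19-dimethyl ester 15-acetate of the target gibberellin (ring B contracted, 10α-CHO) | C=C1[C@@H]2CC[C@H]3[C@]4(C=O)CCC[C@@](C)(C(=O)OC)[C@H]4[C@H](C(=O)OC)[C@]3(C2)[C@@H]1OC(C)=O | intermediate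
29 | target gibberellin (15β-hydroxy-16-methylidene 20-aldehyde 7,19-diacid) | C=C1[C@@H]2CC[C@H]3[C@]4(C=O)CCC[C@@](C)(C(=O)O)[C@H]4[C@H](C(=O)O)[C@]3(C2)[C@@H]1O | target

**Count and risks**

Total steps: 19. Longest linear sequence: 15 (steps 1–5 and 10–19).

Step 11 (key step). What may go wrong: the cycloaddition may not set in below the temperature at which the tert-butyl ester loses isobutene, or the mode with the diene over the ketal side may compete. Fallback, from 17 back to 18: the dienophile is made an enal. i-Bu2AlH at −78 °C should reduce the conjugated methyl ester of 17 to the allylic alcohol triene F1, leaving the tert-butyl ester on the quaternary carbon. MnO2 should give the enal triene F2, a much stronger dienophile whose formyl group again prefers the endo position, so the cycloaddition should run near 110 °C in toluene to the aldehyde adduct F3. Pinnick oxidation (NaClO2, NaH2PO4, 2-methylbut-2-ene) to the carboxylic acid adduct F4 and esterification with TMSCHN2 return to 18.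

Step 18. What may go wrong: hydride shift from C20 to the ring-enlarged ketone may compete with the ring-bond shift, and the aluminium Lewis acid may ionise the allylic acetate or engage the 16-alkene before the hindered epoxide opens. Fallback, from 25 back to 29: the shift is moved ahead of the reduction, to the stage where ring D is a Lewis-acid-tolerant enone. Compound 25 is rearranged with MeAl(OAr)2 to the formyl enone F5. A ketone-selective Luche reduction in aqueous ethanol (NaBH4, CeCl3, the hindered aldehyde held as its hydrate) should give the 15β-hydroxy aldehyde diester F6, and LiOH hydrolysis as in step 19 gives 29. This fallback removes the acetate and alkene problem; it does not by itself suppress the hydride shift.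

Step 19. What may go wrong: the neopentyl, axial C19 ester may resist acyl attack, and prolonged hydroxide exposure may damage the aldehyde by Cannizzaro-type disproportionation. Fallback, from 28 back to 29: the unhindered groups are removed first and the last ester is cleaved at the O–methyl bond instead. K2CO3 in aqueous methanol at rt should remove the acetate and the C7 ester to give the 19-monomethyl ester of the target F7, and SN2 demethylation with lithium propane-1-thiolate in HMPA then gives 29.

**Further compounds**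

F1 | step 11 | allylic alcohol triene (CH2OH in place of the methyl ester of 17) | C1CC[C@@](C)(C(=O)OC(C)(C)C)C=C1/C=C/CC[C@@H]2C/C(=C\CO)C3(C2)OCCO3
F2 | step 11 | enal triene (CHO in place of the methyl ester of 17) | C1CC[C@@](C)(C(=O)OC(C)(C)C)C=C1/C=C/CC[C@@H]2C/C(=C\C=O)C3(C2)OCCO3
F3 | step 11 | aldehyde adduct (6α-CHO analogue of 18) | C1[C@@H]2CC[C@H]3C=C4CCC[C@@](C)(C(=O)OC(C)(C)C)[C@H]4[C@@H](C=O)[C@]3(C2)C15OCCO5
F4 | step 11 | carboxylic acid adduct (6α-CO2H analogue of 18) | C1[C@@H]2CC[C@H]3C=C4CCC[C@@](C)(C(=O)OC(C)(C)C)[C@H]4[C@@H](C(=O)O)[C@]3(C2)C15OCCO5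
F5 | step 18 | formyl enone (16-methylidene-15-oxo 20-aldehyde 7,19-dimethyl ester) | C=C1[C@@H]2CC[C@H]3[C@]4(C=O)CCC[C@@](C)(C(=O)OC)[C@H]4[C@H](C(=O)OC)[C@]3(C2)C1=O
F6 | step 18 | 15β-hydroxy aldehyde diester (7,19-dimethyl ester of the target) | C=C1[C@@H]2CC[C@H]3[C@]4(C=O)CCC[C@@](C)(C(=O)OC)[C@H]4[C@H](C(=O)OC)[C@]3(C2)[C@@H]1O
F7 | step 19 | 19-monomethyl ester of the target | C=C1[C@@H]2CC[C@H]3[C@]4(C=O)CCC[C@@](C)(C(=O)OC)[C@H]4[C@H](C(=O)O)[C@]3(C2)[C@@H]1O
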